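## Retrosynthetic overview

1. The (Z)-cinnamate comes from syn-semihydrogenation of the 3-phenylpropiolate, itself made by acylating the tertiary guaia-3,11-dien-10-ol with a phenylpropiolic unit assembled from phenylacetylene and CO2.
2. The C10 carbinol comes from face-selective methyl addition to a trans-fused 14-norguaia-3,11-dien-10-one (hydroazulenone).
3. The seven-membered ring comes from a regioselective one-carbon ring expansion of a trans-hydrindan-4-one (CH2 inserted on the methylene side of the ketone). This is the pivotal step; it moves the ketone from β to γ of the isopropenyl-bearing carbon.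
4. The hydrindanone comes from axial conjugate isopropenylation of its enone; the cyclopentene comes from ring-closing metathesis of a trans-2-allyl-3-isopropenylcyclohexanone.
5. That ketone comes from a catalytic asymmetric conjugate isopropenylation/enolate allylation of cyclohex-2-en-1-one. Ring order: six-membered ring (bought), then cyclopentene (RCM), then six enlarged to seven.

Assumption: the target SMILES encodes the trans-fused (3aS,4S,7S,8aR) isomer (guaiane numbering 1S,5R,7S,10S; 4-O cis to H-3a), and that isomer is made.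

## Route

Step 1
Reactants: 1 cyclohex-2-en-1-one; 2 isopropenylmagnesium bromide; 3 allyl bromide
Product: 7 (2S,3R)-2-(prop-2-en-1-yl)-3-(prop-1-en-2-yl)cyclohexan-1-one, via B-isopropenyl-9-BBN 4 (not isolated), via 9-BBN enolate 5 (not isolated), via lithium enolate 6 (not isolated)
Conditions: 2, B-MeO-9-BBN, THF/hexane, 0 °C → rt, Mg salts filtered off, solvent switched to toluene; 1, [Rh(OMe)(cod)]2 (1.5 mol%), (R)-BINAP (3.3 mol%), toluene, 80 °C; then n-BuLi, THF, −78 °C; 3, −78 → 0 °C
Reagents that add atoms: none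
Why: Proposed new method: rhodium–BINAP conjugate transfer of an α-branched alkenyl group from a B-alkenyl-9-BBN under anhydrous conditions, with capture of the boron enolate, has not been shown; the sp2 group should transmetallate from boron to the monovalent rhodium methoxide/oxa-π-allyl far faster than the bicyclic alkyl groups, insert into the enone on the face set by (R)-BINAP (3R) and release 9-BBN enolate 5, which after B→Li exchange is allylated anti to the C3 substituent (2S, trans); closest known reaction type: Hayashi–Miyaura asymmetric 1,4-addition of B-aryl-9-BBN reagents followed by allylation of the boron enolate.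

Step 2
Reactants: 7
Product: 8 (3aS,7aR)-1-methyl-3,3a,5,6,7,7a-hexahydro-4H-inden-4-one
Conditions: second-generation Grubbs catalyst RuCl2(=CHPh)(PCy3)(H2IMes) (3 mol%), CH2Cl2 (0.01 M), 40 °C
Reagents that add atoms: none
Why: Ring-closing metathesis of the vicinal trans-diequatorial allyl and isopropenyl groups closes the 1-methylcyclopentene with loss of ethene; no stereocentre is touched, so the trans ring fusion is inherited from 7.

Step 3
Reactants: 8
Product: 10 (3aS,7aR)-1-methyl-3,3a,7,7a-tetrahydro-4H-inden-4-one, via silyl enol ether 9 (not isolated)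
Conditions: LiN(i-Pr)2, Me3SiCl, THF, −78 °C; then Pd(OAc)2 (1.1 equiv), MeCN, rt
Reagents that add atoms: none
Why: Saegusa–Ito oxidation: kinetic deprotonation takes the unhindered C5 methylene proton and not the ring-fusion methine, and palladium-mediated β-hydride elimination from the silyl enol ether gives the C5=C6 enone with C3a and C7a untouched.

Step 4
Reactants: 10; 2 isopropenylmagnesium bromide
Product: 11 (3aS,6R,7aR)-1-methyl-6-(prop-1-en-2-yl)-3,3a,5,6,7,7a-hexahydro-4H-inden-4-one
Conditions: 2 (1.5 equiv), CuBr·SMe2 (20 mol%), THF, −78 → −40 °C; then H2O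
Reagents that add atoms: none
Why: Copper-catalysed conjugate addition: stereoelectronically controlled axial attack on the rigid trans-fused cyclohexenone, anti to the C7a–C1 bond (the rule for 5-substituted cyclohexenones), places the isopropenyl group cis to H-7a (6R).

Step 5
Reactants: 11
Product: 13 (3aS,7S,8aR)-1-methyl-7-(prop-1-en-2-yl)-3,3a,5,6,7,8-hexahydroazulen-4(8aH)-one, via C-silyl ketone 12 (not isolated)
Conditions: Me3SiCHN2 (1.3 equiv), AlMe3 (1.2 equiv), CH2Cl2, −78 → −20 °C; then 1 M HCl, THF, 0 °C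
Reagents that add atoms: (trimethylsilyl)diazomethane, C[Si](C)(C)C=[N+]=[N-]
Why: Lewis-acid-promoted diazoalkane–ketone homologation (Tiffeneau–Demjanov-type 1,2-shift): the diazo carbon adds to the AlMe3-activated carbonyl and the less substituted C4–C5 bond migrates with loss of N2, so CH2 is inserted on the methylene side; protodesilylation gives the cycloheptanone, and no base is present to disturb the epimerisable ring-fusion centre.

Step 6
Reactants: 13
Product: 14 (3aS,4S,7S,8aR)-1,4-dimethyl-7-(prop-1-en-2-yl)-3,3a,4,5,6,7,8,8a-octahydroazulen-4-ol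
Conditions: MeAl(OAr)2 (3 equiv; Ar = 2,6-di-tert-butyl-4-methylphenyl), MeLi (3 equiv), toluene, −78 °C; then aq. potassium sodium tartrate
Reagents that add atoms: methyllithium, [Li]C
Why: Amphiphilic carbonyl methylation: the very bulky aluminium phenoxide binds the ketone on its open face (syn to the axial H-3a), so MeLi is delivered to the opposite, axial-type face, giving CH3 anti and OH syn to H-3a (4S); uncomplexed MeLi or MeMgBr is expected to favour the C4 epimer.

Step 7
Reactants: 14; 15 phenylacetylene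
Product: 20 (3aS,4S,7S,8aR)-1,4-dimethyl-7-(prop-1-en-2-yl)-3,3a,4,5,6,7,8,8a-octahydroazulen-4-yl 3-phenylprop-2-ynoate, via lithium phenylacetylide 16 (not isolated), via lithium 3-phenylprop-2-ynoate 17 (not isolated), via mixed pivalic anhydride 18 (not isolated), via lithium alkoxide 19 (not isolated)
Conditions: 15, n-BuLi, THF, −78 °C; CO2, −78 → 0 °C; t-BuCOCl, 0 °C; then 19 (from 14, n-BuLi, THF, −78 °C), −78 → 0 °C
Reagents that add atoms: carbon dioxide, O=C=O
Why: Acetylide carboxylation followed by mixed-anhydride acylation: the tertiary lithium alkoxide attacks the unhindered alkynoyl carbonyl (the pivaloyl carbonyl is shielded), which esterifies the hindered C4–O without ionising it, so the C4 configuration is retained.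

Step 8
Reactants: 20
Product: 21 (3aS,4S,7S,8aR)-1,4-dimethyl-7-(prop-1-en-2-yl)-3,3a,4,5,6,7,8,8a-octahydroazulen-4-yl (2Z)-3-phenylprop-2-enoate
Conditions: H2 (1 atm), Pd/CaCO3 poisoned with Pb(OAc)2, quinoline, EtOAc, rt, stopped after 1 equiv H2
Reagents that add atoms: none
Why: Lindlar-type semihydrogenation: syn delivery of H2 to the aryl ynoate on lead-poisoned palladium gives the (Z)-cinnamate, and the poisoned catalyst leaves the isopropenyl and trisubstituted ring alkenes alone.

## Compound list

1 | cyclohex-2-en-1-one | O=C1C=CCCC1 | starting material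
2 | isopropenylmagnesium bromide (prop-1-en-2-ylmagnesium bromide) | CC(=C)[Mg]Br | starting material
3 | allyl bromide (3-bromoprop-1-ene) | C=CCBr | starting material
4 | 9-(prop-1-en-2-yl)-9-borabicyclo[3.3.1]nonane (B-isopropenyl-9-BBN) | C=C(C)B1C2CCCC1CCC2 | intermediate
5 | 9-{[(3R)-3-(prop-1-en-2-yl)cyclohex-1-en-1-yl]oxy}-9-borabicyclo[3.3.1]nonane | C=C(C)[C@@H]1CCCC(OB2C3CCCC2CCC3)=C1 | intermediate
6 | lithium (3R)-3-(prop-1-en-2-yl)cyclohex-1-en-1-olate | [Li+].C=C(C)[C@@H]1CCCC([O-])=C1 | intermediate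
7 | (2S,3R)-2-(prop-2-en-1-yl)-3-(prop-1-en-2-yl)cyclohexan-1-one (trans) | O=C1CCC[C@@H](C(C)=C)[C@@H]1CC=C | intermediate
8 | (3aS,7aR)-1-methyl-3,3a,5,6,7,7a-hexahydro-4H-inden-4-one (trans-fused) | C1CC(=O)[C@H]2CC=C(C)[C@@H]2C1 | intermediate
9 | (3aS,7aR)-1-methyl-4-[(trimethylsilyl)oxy]-3a,6,7,7a-tetrahydro-3H-indene | C1C=C(O[Si](C)(C)C)[C@H]2CC=C(C)[C@@H]2C1 | intermediate
10 | (3aS,7aR)-1-methyl-3,3a,7,7a-tetrahydro-4H-inden-4-one | C1=CC(=O)[C@H]2CC=C(C)[C@@H]2C1 | intermediate
11 | (3aS,6R,7aR)-1-methyl-6-(prop-1-en-2-yl)-3,3a,5,6,7,7a-hexahydro-4H-inden-4-one (isopropenyl cis to H-7a) | C=C(C)[C@H]1CC(=O)[C@H]2CC=C(C)[C@@H]2C1 | intermediate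
12 | 5-(trimethylsilyl) derivative of 13 (C5 epimers) | C=C(C)[C@H]1CC([Si](C)(C)C)C(=O)[C@H]2CC=C(C)[C@@H]2C1 | intermediate
13 | (3aS,7S,8aR)-1-methyl-7-(prop-1-en-2-yl)-3,3a,5,6,7,8-hexahydroazulen-4(8aH)-one (14-norguaia-3,11-dien-10-one; same geometry at the isopropenyl carbon as 11, descriptor changes by CIP priority only) | C=C(C)[C@H]1CCC(=O)[C@H]2CC=C(C)[C@@H]2C1 | intermediate
14 | (3aS,4S,7S,8aR)-1,4-dimethyl-7-(prop-1-en-2-yl)-3,3a,4,5,6,7,8,8a-octahydroazulen-4-ol (guaia-3,11-dien-10-ol) | C=C(C)[C@H]1CC[C@](C)(O)[C@H]2CC=C(C)[C@@H]2C1 | intermediate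
15 | phenylacetylene (ethynylbenzene) | C#Cc1ccccc1 | starting material
16 | lithium phenylacetylide | [Li+].[C-]#Cc1ccccc1 | intermediate
17 | lithium 3-phenylprop-2-ynoate | [Li+].[O-]C(=O)C#Cc1ccccc1 | intermediate
18 | 2,2-dimethylpropanoic 3-phenylprop-2-ynoic anhydride | CC(C)(C)C(=O)OC(=O)C#Cc1ccccc1 | intermediate
19 | lithium (3aS,4S,7S,8aR)-1,4-dimethyl-7-(prop-1-en-2-yl)-3,3a,4,5,6,7,8,8a-octahydroazulen-4-olate | [Li+].C=C(C)[C@H]1CC[C@](C)([O-])[C@H]2CC=C(C)[C@@H]2C1 | intermediate
20 | (3aS,4S,7S,8aR)-1,4-dimethyl-7-(prop-1-en-2-yl)-3,3a,4,5,6,7,8,8a-octahydroazulen-4-yl 3-phenylprop-2-ynoate | C=C(C)[C@H]1CC[C@](C)(OC(=O)C#Cc2ccccc2)[C@H]2CC=C(C)[C@@H]2C1 | intermediate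
21 | (3aS,4S,7S,8aR)-1,4-dimethyl-7-(prop-1-en-2-yl)-3,3a,4,5,6,7,8,8a-octahydroazulen-4-yl (2Z)-3-phenylprop-2-enoate | C=C(C)[C@H]1CC[C@](C)(OC(=O)/C=C\c2ccccc2)[C@H]2CC=C(C)[C@@H]2C1 | target

## Step count and risk

Total step count: 8. Longest linear sequence: 8 (1 → 21).

**Step 1 (proposed new method).** The α-branched alkenyl group may transfer sluggishly from the 9-BBN reagent, residual magnesium salts may poison the rhodium catalyst, or the ee may erode at 80 °C. The fallback uses known chemistry, sets out from 1 and comes back at 11. Aqueous Hayashi–Miyaura addition of potassium isopropenyltrifluoroborate to 1 ([Rh(cod)2]BF4, (R)-BINAP, toluene/H2O, 100 °C) gives (R)-3-(prop-1-en-2-yl)cyclohexan-1-one F1. Kinetic silylation on the side away from the substituent (LiN(i-Pr)2, Me3SiCl, THF, −78 °C) gives trimethyl{[(5R)-5-(prop-1-en-2-yl)cyclohex-1-en-1-yl]oxy}silane F2. Saegusa–Ito oxidation (Pd(OAc)2, MeCN) gives (R)-5-(prop-1-en-2-yl)cyclohex-2-en-1-one F3; the achiral conjugated regioisomer from the minor enol ether is removed by chromatography. Copper-catalysed addition of 2 (CuBr·SMe2, THF, −78 °C), trans to the existing substituent, gives C2-symmetric (3R,5R)-3,5-di(prop-1-en-2-yl)cyclohexan-1-one F4. Its two α-carbons are homotopic, so enolisation and allylation with 3 (LiN(i-Pr)2, THF, −78 → 0 °C) is regiochemically unambiguous and gives (2S,3R,5R)-2-(prop-2-en-1-yl)-3,5-di(prop-1-en-2-yl)cyclohexan-1-one F5, with the allyl group anti to the neighbouring isopropenyl. Ring-closing metathesis of F5 (second-generation Grubbs catalyst RuCl2(=CHPh)(PCy3)(H2IMes), CH2Cl2, 40 °C) engages only the adjacent isopropenyl group and delivers 11.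

**Step 5 (ring expansion).** The ring-fusion methine might migrate in part, the Lewis acid might trigger a carbonyl-ene closure of the axial isopropenyl group onto the activated ketone, or a second homologation might occur. The fallback is a regiospecific cyclopropanol-based ring expansion that sets out from 10 and comes back at 13. Conjugate addition of 2 to 10 with silyl trapping (CuBr·SMe2, Me3SiCl, THF, −78 °C) gives trimethyl{[(3aS,6R,7aR)-1-methyl-6-(prop-1-en-2-yl)-3a,6,7,7a-tetrahydro-3H-inden-4-yl]oxy}silane F6. Simmons–Smith cyclopropanation of the electron-rich enol ether (Et2Zn, CH2I2, CH2Cl2, 0 °C) gives the fused siloxycyclopropane F7. Oxidative cleavage of its internal bond (FeCl3, DMF, 0 °C; Ito–Saegusa-type radical ring expansion) gives (3aS,8aR)-6-chloro-1-methyl-7-(prop-1-en-2-yl)-3,3a,5,6,7,8-hexahydroazulen-4(8aH)-one F8. Radical dechlorination (Bu3SnH, AIBN, benzene, 80 °C) gives 13. The new CH2 can only end up between the carbonyl and the former enol carbon, and the free ketone never meets a strong Lewis acid.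

**Step 6 (C4 configuration).** Facial selectivity on the flexible cycloheptanone is the least predictable element of the route, and the aluminium-complexed ketone may react slowly. The fallback sets out from 13 and comes back at 14. Corey–Chaykovsky epoxidation with dimethylsulfonium methylide (Me3SI, KN(SiMe3)2, THF, −10 °C), a small irreversible nucleophile that favours axial-type attack, gives (3aS,4S,7S,8aR)-1-methyl-7-(prop-1-en-2-yl)-3,3a,5,6,7,8-hexahydro-8aH-spiro[azulene-4,2'-oxirane] F9, with oxygen cis to H-3a. Reductive opening at the CH2 terminus (LiEt3BH, THF, 0 °C) gives 14. If the sulfonium ylide gives the wrong face, the reversible oxosulfonium ylide gives the complementary epoxide.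

Further compounds
F1 | step 1 | (R)-3-(prop-1-en-2-yl)cyclohexan-1-one | C=C(C)[C@@H]1CCCC(=O)C1
F2 | step 1 | trimethyl{[(5R)-5-(prop-1-en-2-yl)cyclohex-1-en-1-yl]oxy}silane | C=C(C)[C@@H]1CCC=C(O[Si](C)(C)C)C1
F3 | step 1 | (R)-5-(prop-1-en-2-yl)cyclohex-2-en-1-one | C=C(C)[C@@H]1CC=CC(=O)C1
F4 | step 1 | (3R,5R)-3,5-di(prop-1-en-2-yl)cyclohexan-1-one | C=C(C)[C@H]1CC(=O)C[C@H](C(C)=C)C1
F5 | step 1 | (2S,3R,5R)-2-(prop-2-en-1-yl)-3,5-di(prop-1-en-2-yl)cyclohexan-1-one | C=C(C)[C@H]1CC(=O)[C@@H](CC=C)[C@H](C(C)=C)C1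
F6 | step 5 | trimethyl{[(3aS,6R,7aR)-1-methyl-6-(prop-1-en-2-yl)-3a,6,7,7a-tetrahydro-3H-inden-4-yl]oxy}silane | C=C(C)[C@H]1C=C(O[Si](C)(C)C)[C@H]2CC=C(C)[C@@H]2C1
F7 | step 5 | fused siloxycyclopropane from CH2 addition across C4=C5 of F6 (cyclopropane face not specified) | C=C(C)[C@H]1C2CC2(O[Si](C)(C)C)[C@H]3CC=C(C)[C@@H]3C1
F8 | step 5 | (3aS,8aR)-6-chloro-1-methyl-7-(prop-1-en-2-yl)-3,3a,5,6,7,8-hexahydroazulen-4(8aH)-one (C6 epimers) | C=C(C)[C@H]1C(Cl)CC(=O)[C@H]2CC=C(C)[C@@H]2C1
F9 | step 6 | (3aS,4S,7S,8aR)-1-methyl-7-(prop-1-en-2-yl)-3,3a,5,6,7,8-hexahydro-8aH-spiro[azulene-4,2'-oxirane] | C=C(C)[C@H]1CC[C@]2(OC2)[C@H]3CC=C(C)[C@@H]3C1
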